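**Assumption:** the target has no stereocentre (it is achiral, so no enantiomer question arises), and dimethyl pentadecanedioate is bought as such.

## Retrosynthetic overview

1. Target ⇒ bis(methoxyquinone) ⇒ bis(hydroxyquinone) ⇒ tethered bis(2-methyl-5-alkylresorcinol). The O-methyl and the two extra ring oxygens are added after aromatisation (para-oxidation, O-methylation, epoxidation/isomerisation), as in sorgoleone-type pathways.
2. Both resorcinol rings ⇒ C2-to-C7 aldol condensation, aromatisation and decarboxylation of a tethered bis(4-methyl-3,5,7-trioxo acid). This is the tetraketide an alkylresorcinol synthase would build on each end of the C15 diacid.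
3. Bis(triketo acid) ⇒ CO2 + bis(1,3,5-triketone) ⇒ dimethyl pentadecanedioate + two 3-methylpentane-2,4-dione units. The C-methyl enters with the chain, like a methylmalonate extender.
4. Ring order: ring A and ring B are formed at the same time, in one flask (step 2); no ring is bought.

## Route

Step 1
Reactants: 1 dimethyl pentadecanedioate; 2 3-methylpentane-2,4-dione
Product: 4 bis(triketone) 3,23-dimethylpentacosane-2,4,6,20,22,24-hexaone, via dilithio-3-methylpentane-2,4-dione 3 (not isolated)
Conditions: 2 (5 equiv), LiN(i-Pr)2 (10 equiv), THF, 0 °C; then 1, 0 °C → rt; aq HCl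
Reagents that add atoms: none
Why: Dianion Claisen condensation (Hauser–Harris acylation of a β-diketone dianion), in which the terminal carbanion of 3 is the only reactive site, each new triketone end is at once deprotonated to an unreactive dianion that stops over-acylation, and the two CHMe centres formed are enolisable and later become aromatic carbons, so no stereocontrol is needed.

Step 2
Reactants: 4 bis(triketone) 3,23-dimethylpentacosane-2,4,6,20,22,24-hexaone
Product: 8 bis-resorcinol 5,5'-(tridecane-1,13-diyl)bis(2-methylbenzene-1,3-diol), via hexalithium bis(trienolate) 5 (not isolated), via bis(4-methyl-3,5,7-trioxo acid) lithium salt 6 (not isolated), via bis(β-resorcylic acid) 7 (not isolated)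
Conditions: LiN(i-Pr)2 (7 equiv), THF, −78 → 0 °C; CO2 (g), −78 °C → rt; 10% aq KOH, rt, 16 h; then HCl to pH 1, 90 °C, 1 h
Reagents that add atoms: none
Why: Biomimetic polyketide cyclisation (Harris trianion carboxylation, then intramolecular C2-to-C7 aldol condensation/aromatisation and decarboxylation of the β-resorcylic acid), in which the kinetic third deprotonation takes each terminal methyl, the carboxylate placed there makes C2 the one readily enolised nucleophile so each chain end closes only to the 6-alkyl-2,4-dihydroxy-3-methylbenzoate, and the electron-rich acid then loses the CO2 carbon again on warming in acid, as in the enzymatic decarboxylative alkylresorcinol ring closure; no stereocentre remains.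

Step 3
Reactants: 8 bis-resorcinol 5,5'-(tridecane-1,13-diyl)bis(2-methylbenzene-1,3-diol)
Product: 9 bis(hydroxyquinone) 6,6'-(tridecane-1,13-diyl)bis(2-hydroxy-3-methylcyclohexa-2,5-diene-1,4-dione)
Conditions: ON(SO3K)2 (5 equiv), KH2PO4, H2O/CH2Cl2, methyltrioctylammonium chloride (cat.), rt
Reagents that add atoms: potassium nitrosodisulfonate, [K+].[K+].[O]N(S(=O)(=O)[O-])S(=O)(=O)[O-]
Why: Teuber oxidation, in which the nitroxide radical makes the phenoxyl radical and delivers oxygen to the free para position (the two para sites of each ring are equivalent by symmetry and the carbon between the hydroxyls is blocked by methyl), giving one 2-hydroxy-1,4-benzoquinone per ring with no stereocentre formed.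

Step 4
Reactants: 9 bis(hydroxyquinone) 6,6'-(tridecane-1,13-diyl)bis(2-hydroxy-3-methylcyclohexa-2,5-diene-1,4-dione)
Product: 10 bis(methoxyquinone) 6,6'-(tridecane-1,13-diyl)bis(2-methoxy-3-methylcyclohexa-2,5-diene-1,4-dione)
Conditions: MeOH/CH2Cl2, H2SO4 (cat.), 40 °C
Reagents that add atoms: methanol, CO
Why: Acid-catalysed vinylogous Fischer esterification of a 2-hydroxy-1,4-benzoquinone (addition–elimination of methanol at the vinylogous acid carbon, the reaction type that turns lawsone into 2-methoxy-1,4-naphthoquinone), which under equilibrium control gives the para-quinone methyl ether and creates no stereocentre.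

Step 5
Reactants: 10 bis(methoxyquinone) 6,6'-(tridecane-1,13-diyl)bis(2-methoxy-3-methylcyclohexa-2,5-diene-1,4-dione)
Product: 12 target 3,3'-(tridecane-1,13-diyl)bis(2-hydroxy-5-methoxy-6-methylcyclohexa-2,5-diene-1,4-dione), via bis(epoxyquinone) 11 (not isolated)
Conditions: 30% aq H2O2, Na2CO3 (cat.), THF/EtOH, 0 °C; then H2SO4 in AcOH, rt
Reagents that add atoms: hydrogen peroxide, OO
Why: Weitz–Scheffer nucleophilic epoxidation takes place at the alkyl/H double bond (hydroperoxide adds to the unsubstituted carbon, while the methoxy-bearing double bond is a deactivated vinylogous ester), and the acid-catalysed epoxyquinone-to-hydroxyquinone isomerisation (the reaction type that gives phthiocol from menadione oxide) opens the epoxide at the tertiary carbon and loses the neighbouring proton, leaving OH on the former C–H carbon next to the chain and destroying the transient epoxide stereocentres.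

## Compound list

1 | dimethyl pentadecanedioate | COC(=O)CCCCCCCCCCCCCC(=O)OC | starting material
2 | 3-methylpentane-2,4-dione | CC(=O)C(C)C(C)=O | starting material
3 | dilithio-3-methylpentane-2,4-dione (dianion drawn as bis-enolate; not isolated) | [Li+].[Li+].C=C([O-])C(C)=C(C)[O-] | intermediate
4 | 3,23-dimethylpentacosane-2,4,6,20,22,24-hexaone (keto–enol mixture; the two CHMe centres are labile and unassigned) | CC(=O)C(C)C(=O)CC(=O)CCCCCCCCCCCCCC(=O)CC(=O)C(C)C(C)=O | intermediate
5 | hexalithium bis(trienolate) of 4 (not isolated) | [Li+].[Li+].[Li+].[Li+].[Li+].[Li+].C=C([O-])C(C)=C([O-])C=C([O-])CCCCCCCCCCCCCC([O-])=CC([O-])=C(C)C([O-])=C | intermediate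
6 | 4,24-dimethyl-3,5,7,21,23,25-hexaoxoheptacosanedioic acid (present as its lithium salt; not isolated) | OC(=O)CC(=O)C(C)C(=O)CC(=O)CCCCCCCCCCCCCC(=O)CC(=O)C(C)C(=O)CC(O)=O | intermediate
7 | 6,6'-(tridecane-1,13-diyl)bis(2,4-dihydroxy-3-methylbenzoic acid) (not isolated) | OC(=O)c1c(O)c(C)c(O)cc1CCCCCCCCCCCCCc1cc(O)c(C)c(O)c1C(O)=O | intermediate
8 | 5,5'-(tridecane-1,13-diyl)bis(2-methylbenzene-1,3-diol) | Cc1c(O)cc(CCCCCCCCCCCCCc2cc(O)c(C)c(O)c2)cc1O | intermediate
9 | 6,6'-(tridecane-1,13-diyl)bis(2-hydroxy-3-methylcyclohexa-2,5-diene-1,4-dione) | CC1=C(O)C(=O)C(CCCCCCCCCCCCCC2=CC(=O)C(C)=C(O)C2=O)=CC1=O | intermediate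
10 | 6,6'-(tridecane-1,13-diyl)bis(2-methoxy-3-methylcyclohexa-2,5-diene-1,4-dione) | COC1=C(C)C(=O)C=C(CCCCCCCCCCCCCC2=CC(=O)C(C)=C(OC)C2=O)C1=O | intermediate
11 | 1,13-bis(3-methoxy-4-methyl-2,5-dioxo-7-oxabicyclo[4.1.0]hept-3-en-1-yl)tridecane (cis-epoxides, mixture of stereoisomers; not isolated) | COC1=C(C)C(=O)C2OC2(CCCCCCCCCCCCCC34OC3C(=O)C(C)=C(OC)C4=O)C1=O | intermediate
12 | 3,3'-(tridecane-1,13-diyl)bis(2-hydroxy-5-methoxy-6-methylcyclohexa-2,5-diene-1,4-dione) (CNP0110425.0, achiral) | COC1=C(C)C(=O)C(O)=C(CCCCCCCCCCCCCC2=C(O)C(=O)C(C)=C(OC)C2=O)C1=O | target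

## Step count and risks

Total step count: 5. Longest linear sequence: 5 steps (1 → 4 → 8 → 9 → 10 → 12).

The three steps most likely to fail:

**Step 2 (highest risk).** The hexaanion may be poorly soluble or carboxylate incompletely, and hydroxide cleavage of the 2-methyl-1,3-diketone can compete with ring closure. The fallback puts the carboxyl carbon in before the chain is joined; it sets out from 2 and comes back to the route at 8. Dianion 3 is quenched with dimethyl carbonate to give methyl 4-methyl-3,5-dioxohexanoate F3. Its trilithium trianion (LiN(i-Pr)2, 3 equiv, THF) is acylated at the terminal methyl by both ester groups of 1 to give dimethyl 4,24-dimethyl-3,5,7,21,23,25-hexaoxoheptacosanedioate F4. Aqueous carbonate buffer (about pH 10) closes both ends by the same C2-to-C7 aldol to give dimethyl 6,6'-(tridecane-1,13-diyl)bis(2,4-dihydroxy-3-methylbenzoate) F5. Aqueous KOH at reflux followed by acid saponifies and decarboxylates F5 to 8.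

**Step 1.** The enolisable aliphatic diester can be deprotonated instead of acylated, and half-acylated material can build up. The fallback replaces the Claisen condensation by aldol addition and oxidation; it sets out from 1 and comes back at 4. i-Bu2AlH (CH2Cl2, −78 °C) reduces 1 to pentadecanedial F1. Dianion 3 adds through its terminal carbon to both aldehydes to give 6,20-dihydroxy-3,23-dimethylpentacosane-2,4,22,24-tetraone F2 (mixture of stereoisomers). Dess–Martin periodinane oxidises both carbinols to give 4.

**Step 5.** Alkaline peroxide may attack the methoxy-bearing carbon, or the acid step may give acyl-shift (ring-contracted) products. The fallback is a Thiele–Winter acetoxylation; it sets out from 10 and comes back at 12. Ac2O with catalytic HClO4 adds acetate at the only free ring position and acetylates both quinone oxygens, giving 1,13-bis(2,3,6-triacetoxy-5-methoxy-4-methylphenyl)tridecane F6. HCl in methanol removes the six acetates, and the hydroxyhydroquinone formed is oxidised by air (or FeCl3) to 12.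

Further compounds
F1 | step 1 | pentadecanedial | O=CCCCCCCCCCCCCCC=O
F2 | step 1 | 6,20-dihydroxy-3,23-dimethylpentacosane-2,4,22,24-tetraone (mixture of stereoisomers) | CC(=O)C(C)C(=O)CC(O)CCCCCCCCCCCCCC(O)CC(=O)C(C)C(C)=O
F3 | step 2 | methyl 4-methyl-3,5-dioxohexanoate | COC(=O)CC(=O)C(C)C(C)=O
F4 | step 2 | dimethyl 4,24-dimethyl-3,5,7,21,23,25-hexaoxoheptacosanedioate | COC(=O)CC(=O)C(C)C(=O)CC(=O)CCCCCCCCCCCCCC(=O)CC(=O)C(C)C(=O)CC(=O)OC
F5 | step 2 | dimethyl 6,6'-(tridecane-1,13-diyl)bis(2,4-dihydroxy-3-methylbenzoate) | COC(=O)c1c(O)c(C)c(O)cc1CCCCCCCCCCCCCc1cc(O)c(C)c(O)c1C(=O)OC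
F6 | step 5 | 1,13-bis(2,3,6-triacetoxy-5-methoxy-4-methylphenyl)tridecane | COc1c(C)c(OC(C)=O)c(OC(C)=O)c(CCCCCCCCCCCCCc2c(OC(C)=O)c(OC(C)=O)c(C)c(OC)c2OC(C)=O)c1OC(C)=O
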